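Starting material is conserved: counted as starting material, what has gone into the flask stands as free starting material, as the complexes, as target or as self-condensation product, so you can reckon the target by reckoning the loss.

| flask | starting material | second substrate | precatalyst | time | remark |
|---|---|---|---|---|---|
| Saturday's | 0.020 M (fed, over 4.0 h) | 0.0800 M | 1.6 µM | 10 h | all else is in the flask from the start; the feed brings no volume worth counting |
| Friday's | 0.020 M | 0.0800 M | 1.6 µM | 10 h | everything together at the start |
| Thursday's | 0.020 M | 0.0800 M (fed, over 4.0 h) | 1.6 µM | 10 h | all else is in the flask from the start; the feed brings no volume worth counting |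

* the flask with the highest amount of target, in percent of the starting material charged ("all alike" if they lie within 1.5 percentage points) (Saturday's / Friday's / Thursday's / all alike)
* final target, as a percentage of the starting material charged, in Saturday's
* final target, as a percentage of the starting material charged, in Friday's
* final target, as a percentage of the starting material charged, in Thursday's

- in percentages every species weighs as the starting material in it: one self-condensation product counts as two
- a step written with two of one species runs at k times the square of its concentration and takes two of it each time
- run time (Saturday's): 10 h

    starting material + enzyme ⇌ starting complex (K1 = 53 M⁻¹, k1 = 660 M⁻¹ s⁻¹)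
    second substrate + precatalyst → enzyme + spent reagent (k2 = 0.0014 M⁻¹ s⁻¹)
    ternary complex → enzyme + target (k3 = 2.1 s⁻¹)
    second substrate + starting complex ⇌ ternary complex (K4 = 31 M⁻¹, k4 = 4300 M⁻¹ s⁻¹)
    2 starting material → self-condensation product (k5 = 6.2 × 10⁻⁴ M⁻¹ s⁻¹)
    enzyme ⇌ dormant form (K6 = 21, k6 = 1.1 × 10⁻⁵ s⁻¹)

The self-condensation, with rate constant k = 6.2 × 10⁻⁴ M⁻¹ s⁻¹, runs as soon as starting material is there, but the enzyme must first be made from precatalyst by the second substrate, with rate constant 0.0014 M⁻¹ s⁻¹. At the charged amounts, that wake-up takes a mean time τ = 2.48 h, and the condensation's first half-life is 11.2 h, so τ is the shorter of the two. Suppose the catalyst sleeps for τ and condensation runs unopposed, with c the starting-material charge and x = 2kcτ. The fraction lost is then x over one plus x, which I call the wake-up loss: 18.1 % for Friday's.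

To bracket Friday's, I count condensation over one precatalyst half-life at the charged second substrate, 1.7 h, for a low estimate of the loss, 13.3 %, and over two for a high one, 23.5 %. My estimate of target therefore runs from 76.5 % to 86.7 %, and my point is 81.9 %. In Thursday's, the feed delays the wake-up by half the feeding time, so the window is 4.48 h, the loss 28.6 % and the target 71.4 %, below Friday's floor. In Saturday's, supposing the concentration rises with nothing consumed, condensation takes 2.84 % by τ and 11.9 % by the end of the feed, so my estimate of target runs from 88.1 % to 97.2 %, with its floor above my Friday's ceiling.

The forecast, which holds that activation “limits early turnover”, names Saturday's, with 90.5 % there, 80 % in Friday's and 71 % in Thursday's. Its Saturday's and Friday's values stand inside my brackets, though its Friday's value lies below my point.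

The simulation gives Saturday's as the highest, with 90.4 % there, 80.2 % in Friday's and 70.2 % in Thursday's.

Thursday's self-condensation product stood at 24.1 % at 4.00 h and 27.8 % at 10.0 h, beside a wake-up loss of 28.6 %; Friday's ended at 19.1 %, beside 18.1 %. At 5.15 h in Thursday's, the forward step to the starting complex used starting material 38 times as fast as condensation did. Now take Thursday's neighbour with 0.020 M of second substrate: its window of 11.9 h exceeds the run, so the wake-up loss, reckoned over 10 h, is 47.2 %, with starting material left over. That flask ends with 41.7 % condensed, 37.0 % starting material and 21.2 % target.

The constants belong to no real substance, and the outcome is calculated.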